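**Plan**

- Retrosynthesis: the two gallate ester C–O bonds are cut first, then the interflavan bond C4(middle)–C6(bottom). In the top unit the cuts are C4–C4a (key), O1–C2, C3–C4 and C4(top)–C8(middle), which leaves (−)-epicatechin, (+)-catechin, an acetophenone, a phenol and a protected gallic acid.
- Forward: epicatechin is benzylated, brominated, silylated and formylated at C8. Aldol condensation, epoxidation, reduction and etherification build the open-chain top unit on that carbon, and ring C of the top unit is then closed. The middle C4 is oxidised, the free ring A carbons are bromine-capped, the bottom unit is attached at its C6, and desilylation, esterification of both 3-hydroxyls with two molecules of the protected gallic acid, and hydrogenolysis finish.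
- Enabling feature: top C4 is a diarylmethine (bonded to top C4a and middle C8) trans to O3. An aryl ether on C2 holds its ortho carbon (the future C4a) where it closes the six-membered ring C onto C4, so a trans C3–C4 oxirane delivers O3 and the C4 configuration in one event.
- Stereochemistry: middle and bottom C2/C3 come from the chiral pool. Top C3/C4 come from poly-L-leucine-catalysed epoxidation, top C2 from chelation-controlled reduction followed by Mitsunobu inversion, top C4 from inversion at the oxirane during ring closure, and middle C4 from attack anti to the 3-silyloxy group.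

Key step: step 9

Remark: the benzylic oxiranes 9, 10 and 12 bear a 2,4,6-trioxygenated aryl group and are assumed to tolerate only cold, base-buffered handling; each is filtered through triethylamine-deactivated silica and used at once.

Abbreviations: Bn = benzyl; TBS = tert-butyldimethylsilyl; M = the 5,7,3′,4′-tetra-O-benzyl-3-O-TBS-(2R,3R)-epicatechin-8-yl group.

**Route**

Step 1
Reactants: 1 (−)-epicatechin
Product: 2 5,7,3′,4′-tetra-O-benzyl-(−)-epicatechin
Conditions: BnBr, K2CO3, DMF, 0 °C to rt, argon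
Reagents that add atoms: benzyl bromide, BrCc1ccccc1
Why: Williamson ether synthesis in which K2CO3 deprotonates only the four phenols, so the secondary 3-hydroxyl stays free and C2/C3 are untouched.

Step 2
Reactants: 2 5,7,3′,4′-tetra-O-benzyl-(−)-epicatechin
Product: 3 8-bromo-5,7,3′,4′-tetra-O-benzylepicatechin
Conditions: NBS, CH2Cl2, −78 °C to rt
Reagents that add atoms: N-bromosuccinimide, O=C1CCC(=O)N1Br
Why: Electrophilic aromatic bromination goes to C8, the most nucleophilic carbon of ring A in benzylated flavan-3-ols, and provides the handle for one-carbon homologation.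

Step 3
Reactants: 3 8-bromo-5,7,3′,4′-tetra-O-benzylepicatechin
Product: 4 8-bromo-5,7,3′,4′-tetra-O-benzyl-3-O-TBS-epicatechin
Conditions: TBSCl, imidazole, DMF, rt
Reagents that add atoms: tert-butyldimethylsilyl chloride, CC(C)(C)[Si](C)(C)Cl
Why: Silyl ether formation masks the 3-hydroxyl, which would otherwise quench the aryllithium of step 4 and act as a second alcohol in the Mitsunobu reaction of step 8.

Step 4
Reactants: 4 8-bromo-5,7,3′,4′-tetra-O-benzyl-3-O-TBS-epicatechin
Product: 6 8-formyl-5,7,3′,4′-tetra-O-benzyl-3-O-TBS-epicatechin (M–CHO), via aryllithium 5 (not isolated)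
Conditions: n-BuLi, THF, −78 °C; DMF, −78 to 0 °C; then H2O
Reagents that add atoms: N,N-dimethylformamide, CN(C)C=O
Why: Bromine–lithium exchange followed by Bouveault formylation places the future top C4 on C8 of the middle unit, the ortho-alkoxy aryllithium being stable at −78 °C.

Step 5
Reactants: 6 8-formyl-5,7,3′,4′-tetra-O-benzyl-3-O-TBS-epicatechin; 7 3,4-bis(benzyloxy)acetophenone
Product: 8 (E)-1-[3,4-bis(benzyloxy)phenyl]-3-M-prop-2-en-1-one
Conditions: KOH, EtOH–THF, rt
Reagents that add atoms: none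
Why: Claisen–Schmidt (crossed aldol) condensation of the non-enolisable aldehyde with the methyl ketone should give the thermodynamically preferred E-enone and creates the C3–C4 bond of the future top unit.

Step 6
Reactants: 8 (E)-1-[3,4-bis(benzyloxy)phenyl]-3-M-prop-2-en-1-one
Product: 9 [3,4-bis(benzyloxy)phenyl] [(2R,3S)-3-M-oxiran-2-yl] ketone (trans-epoxy ketone)
Conditions: poly-L-leucine, urea–H2O2, DBU, THF, rt
Reagents that add atoms: hydrogen peroxide as its urea adduct, OO.NC(N)=O
Why: Juliá–Colonna epoxidation (Weitz–Scheffer addition of hydroperoxide within the poly-L-leucine helix) should give the trans-(2R,3S)-epoxy ketone, the catalyst selecting the enone face as it does for chalcone and so setting future top C3 and C4, while the non-aqueous basic medium spares the acid-sensitive benzylic oxirane.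

Step 7
Reactants: 9 [3,4-bis(benzyloxy)phenyl] [(2R,3S)-3-M-oxiran-2-yl] ketone
Product: 10 (S)-[3,4-bis(benzyloxy)phenyl][(2S,3S)-3-M-oxiran-2-yl]methanol (erythro epoxy alcohol)
Conditions: Zn(BH4)2, Et2O–THF, −30 °C; then H2O
Reagents that add atoms: none
Why: Chelation-controlled hydride reduction, in which zinc bridges the carbonyl and oxirane oxygens and hydride enters anti to the oxirane C–C bond, should give the erythro (anti) alcohol with the S carbinol centre, as established for trans-α,β-epoxy ketones.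

Step 8
Reactants: 10 (S)-[3,4-bis(benzyloxy)phenyl][(2S,3S)-3-M-oxiran-2-yl]methanol; 11 3,5-bis(benzyloxy)phenol
Product: 12 (2R,3S)-2-{(R)-[3,5-bis(benzyloxy)phenoxy][3,4-bis(benzyloxy)phenyl]methyl}-3-M-oxirane (trans-oxirane, threo aryl ether)
Conditions: PPh3, DIAD, toluene, 0 °C to rt
Reagents that add atoms: none
Why: Mitsunobu etherification displaces the activated benzylic hydroxyl by the phenoxide with inversion (SN2), converting the erythro alcohol into the threo aryl ether with R configuration at future C2, as in the phenol/epoxy-carbinol couplings used to build flavan-3-ols.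

Step 9
Reactants: 12 (2R,3S)-2-{(R)-[3,5-bis(benzyloxy)phenoxy][3,4-bis(benzyloxy)phenyl]methyl}-3-M-oxirane
Product: 13 5,7,3′,4′-tetra-O-benzylepicatechin-(4β→8)-[5,7,3′,4′-tetra-O-benzyl-3-O-TBS-epicatechin] (top unit 2R,3R,4R, top 3-hydroxyl free)
Conditions: BF3·OEt2 (0.2 equiv), CH2Cl2, −78 °C; Et3N quench
Reagents that add atoms: none
Why: BF3 binds the oxirane oxygen and loosens the C4–O bond, which is benzylic to the 2,4,6-trioxygenated ring A of the middle unit; the ortho carbon of the 3,5-bis(benzyloxy)phenyl ether (para to a benzyloxy group) attacks C4 from the side opposite the departing oxygen and the arenium ion loses a proton, which ends on the C3 oxygen. The closest known reaction is the Lewis-acid or fluoroalcohol promoted intramolecular Friedel–Crafts epoxide–arene cyclisation of 3-aryl glycidyl aryl ethers to trans-4-arylchroman-3-ols. Ring C of the top unit closes in a 6-endo-tet mode with respect to the oxirane, the C3–C4 bond lying inside the new six-membered ring and the oxygen staying outside on C3. The new stereocentre C4 is set by inversion of the trans-oxirane carbon, and should a free benzylic cation intervene, closure anti to the BF3-bound C3 oxygen leads to the same 3,4-trans (4β) isomer, while C2 and C3 are carried over unchanged. The step needs attack at C4 and not at C3 (which would give a five-membered ring), secured by the cation-stabilising aryl group on C4, and ring closure faster than hydride shift, secured by the high nucleophilicity of the phloroglucinol-type ring held in a six-membered relationship to C4 and by the low temperature. The two ortho carbons of the ether are equivalent by symmetry and the para carbon cannot reach C4.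

Step 10
Reactants: 13 5,7,3′,4′-tetra-O-benzylepicatechin-(4β→8)-[5,7,3′,4′-tetra-O-benzyl-3-O-TBS-epicatechin]
Product: 14 5,7,3′,4′-tetra-O-benzylepicatechin-(4β→8)-[4β-(2-ethoxyethoxy)-5,7,3′,4′-tetra-O-benzyl-3-O-TBS-epicatechin]
Conditions: DDQ, 2-ethoxyethanol, CH2Cl2, rt
Reagents that add atoms: 2-ethoxyethanol, CCOCCO
Why: DDQ-mediated benzylic oxidation (hydride abstraction) at the middle C4 methylene, whose cation is stabilised by O1, O5 and O7 of the middle ring A, with capture by the alcohol anti to the 3-silyloxy group; the top C4–H is a shielded methine between two ortho-disubstituted rings and should react more slowly, as in oxidations of benzylated flavan dimers to dimeric electrophiles.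

Step 11
Reactants: 14 5,7,3′,4′-tetra-O-benzylepicatechin-(4β→8)-[4β-(2-ethoxyethoxy)-5,7,3′,4′-tetra-O-benzyl-3-O-TBS-epicatechin]
Product: 15 6,8-dibromo-5,7,3′,4′-tetra-O-benzylepicatechin-(4β→8)-[6-bromo-4β-(2-ethoxyethoxy)-5,7,3′,4′-tetra-O-benzyl-3-O-TBS-epicatechin]
Conditions: NBS (3.1 equiv), CH2Cl2, −40 to 0 °C
Reagents that add atoms: N-bromosuccinimide, O=C1CCC(=O)N1Br
Why: Exhaustive electrophilic bromination of the three remaining ring A C–H positions (top C6, top C8, middle C6) caps every nucleophilic carbon of the electrophile so that it cannot self-condense in step 15 (halo-capping).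

Step 12
Reactants: 16 (+)-catechin
Product: 17 5,7,3′,4′-tetra-O-benzyl-(+)-catechin
Conditions: BnBr, K2CO3, DMF, 0 °C to rt, argon
Reagents that add atoms: benzyl bromide, BrCc1ccccc1
Why: Williamson ether synthesis selective for the four phenols, as in step 1.

Step 13
Reactants: 17 5,7,3′,4′-tetra-O-benzyl-(+)-catechin
Product: 18 3,5,7,3′,4′-penta-O-benzylcatechin
Conditions: NaH, BnBr, DMF, 0 °C to rt
Reagents that add atoms: benzyl bromide, BrCc1ccccc1
Why: Williamson benzylation of the 3-alkoxide gives a hydrogenolysable mask that keeps the bottom 3-hydroxyl out of the later galloylation.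

Step 14
Reactants: 18 3,5,7,3′,4′-penta-O-benzylcatechin
Product: 19 8-bromo-3,5,7,3′,4′-penta-O-benzylcatechin
Conditions: NBS, CH2Cl2, −78 °C to rt
Reagents that add atoms: N-bromosuccinimide, O=C1CCC(=O)N1Br
Why: Electrophilic bromination at C8 blocks the more nucleophilic ring A carbon, leaving C6 as the only position open for the interflavan bond.

Step 15
Reactants: 15 tribromo 4β-(2-ethoxyethoxy) dimer; 19 8-bromo-3,5,7,3′,4′-penta-O-benzylcatechin (3 equiv)
Product: 20 6,8-dibromo-5,7,3′,4′-tetra-O-benzylepicatechin-(4β→8)-[6-bromo-5,7,3′,4′-tetra-O-benzyl-3-O-TBS-epicatechin]-(4β→6)-[8-bromo-3,5,7,3′,4′-penta-O-benzylcatechin]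
Conditions: TMSOTf (0.3 equiv), 4 Å molecular sieves, CH2Cl2, −78 to −30 °C
Reagents that add atoms: none
Why: Lewis-acid ionisation of the 4-alkoxy group gives the flavan-4-yl cation, which undergoes Friedel–Crafts attack by C6 of the bromine-capped catechin from the face anti to the 3-silyloxy group, so the new middle C4 centre is 3,4-trans (4β), as in halo-capping syntheses of 4→6-linked procyanidins.

Step 16
Reactants: 20 tetrabromo trimer 3-O-TBS ether
Product: 21 6,8-dibromo-5,7,3′,4′-tetra-O-benzylepicatechin-(4β→8)-[6-bromo-5,7,3′,4′-tetra-O-benzylepicatechin]-(4β→6)-[8-bromo-3,5,7,3′,4′-penta-O-benzylcatechin] (top and middle 3-hydroxyls free)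
Conditions: TBAF, THF, rt to 40 °C
Reagents that add atoms: none
Why: Fluoride-mediated desilylation frees the middle 3-hydroxyl, while benzyl ethers, aryl bromides and the interflavan bonds are inert to TBAF.

Step 17
Reactants: 21 tetrabromo trimer diol; 22 3,4,5-tris(benzyloxy)benzoic acid (2 equiv incorporated, one per hydroxyl; used in excess)
Product: 23 top,middle-3,3-di-O-[3,4,5-tris(benzyloxy)benzoyl] derivative of 21
Conditions: 22 (3 equiv in all), DCC (3 equiv), DMAP (0.5 equiv), CH2Cl2, rt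
Reagents that add atoms: 3,4,5-tris(benzyloxy)benzoic acid (the second molecule of 22), OC(=O)c1cc(OCc2ccccc2)c(OCc2ccccc2)c(OCc2ccccc2)c1
Why: Steglich esterification in which each of the two free secondary hydroxyls (top and middle C3) takes one acyl group from one DCC-activated molecule of 22, so two molecules of the acid are consumed per molecule of 21; the C3 configurations are retained and the bottom C3 oxygen, being benzylated, is not acylated.

Step 18
Reactants: 23 protected bis-gallate trimer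
Product: 24 epicatechin-3-O-gallate-(4β→8)-epicatechin-3-O-gallate-(4β→6)-catechin (CNP0154615.1)
Conditions: H2 (1 atm), Pd(OH)2/C, Et3N, THF–MeOH–H2O, rt; then AcOH
Reagents that add atoms: none
Why: Catalytic hydrogenolysis cleaves all nineteen benzyl ethers and hydrodehalogenates the four aryl bromides while the gallate esters, the O1–C2 bonds and all stereocentres are untouched, triethylamine neutralising the HBr that would otherwise threaten the acid-labile interflavan bonds.

**Compound list**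

1 | (−)-epicatechin | O[C@@H]1Cc2c(O)cc(O)cc2O[C@@H]1c1ccc(O)c(O)c1 | starting material
2 | 5,7,3′,4′-tetra-O-benzyl-(−)-epicatechin | O[C@@H]1Cc2c(OCc9ccccc9)cc(OCc9ccccc9)cc2O[C@@H]1c1ccc(OCc9ccccc9)c(OCc9ccccc9)c1 | intermediate
3 | 8-bromo-5,7,3′,4′-tetra-O-benzylepicatechin | O[C@@H]1Cc2c(OCc9ccccc9)cc(OCc9ccccc9)c(Br)c2O[C@@H]1c1ccc(OCc9ccccc9)c(OCc9ccccc9)c1 | intermediate
4 | 8-bromo-5,7,3′,4′-tetra-O-benzyl-3-O-TBS-epicatechin | CC(C)(C)[Si](C)(C)O[C@@H]1Cc2c(OCc9ccccc9)cc(OCc9ccccc9)c(Br)c2O[C@@H]1c1ccc(OCc9ccccc9)c(OCc9ccccc9)c1 | intermediate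
5 | 8-lithio-5,7,3′,4′-tetra-O-benzyl-3-O-TBS-epicatechin (aryllithium, not isolated) | CC(C)(C)[Si](C)(C)O[C@@H]1Cc2c(OCc9ccccc9)cc(OCc9ccccc9)c([Li])c2O[C@@H]1c1ccc(OCc9ccccc9)c(OCc9ccccc9)c1 | intermediate
6 | 8-formyl-5,7,3′,4′-tetra-O-benzyl-3-O-TBS-epicatechin | CC(C)(C)[Si](C)(C)O[C@@H]1Cc2c(OCc9ccccc9)cc(OCc9ccccc9)c(C=O)c2O[C@@H]1c1ccc(OCc9ccccc9)c(OCc9ccccc9)c1 | intermediate
7 | 3,4-bis(benzyloxy)acetophenone | CC(=O)c1ccc(OCc2ccccc2)c(OCc2ccccc2)c1 | starting material
8 | (E)-1-[3,4-bis(benzyloxy)phenyl]-3-M-prop-2-en-1-one | O=C(/C=C/c3c(OCc9ccccc9)cc(OCc9ccccc9)c4c3O[C@H](c8ccc(OCc9ccccc9)c(OCc9ccccc9)c8)[C@H](O[Si](C)(C)C(C)(C)C)C4)c1ccc(OCc9ccccc9)c(OCc9ccccc9)c1 | intermediate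
9 | [3,4-bis(benzyloxy)phenyl] [(2R,3S)-3-M-oxiran-2-yl] ketone | O=C([C@@H]7O[C@H]7c3c(OCc9ccccc9)cc(OCc9ccccc9)c4c3O[C@H](c8ccc(OCc9ccccc9)c(OCc9ccccc9)c8)[C@H](O[Si](C)(C)C(C)(C)C)C4)c1ccc(OCc9ccccc9)c(OCc9ccccc9)c1 | intermediate
10 | (S)-[3,4-bis(benzyloxy)phenyl][(2S,3S)-3-M-oxiran-2-yl]methanol (erythro) | O[C@H]([C@@H]7O[C@H]7c3c(OCc9ccccc9)cc(OCc9ccccc9)c4c3O[C@H](c8ccc(OCc9ccccc9)c(OCc9ccccc9)c8)[C@H](O[Si](C)(C)C(C)(C)C)C4)c1ccc(OCc9ccccc9)c(OCc9ccccc9)c1 | intermediate
11 | 3,5-bis(benzyloxy)phenol | Oc1cc(OCc2ccccc2)cc(OCc2ccccc2)c1 | starting material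
12 | (2R,3S)-2-{(R)-[3,5-bis(benzyloxy)phenoxy][3,4-bis(benzyloxy)phenyl]methyl}-3-M-oxirane (threo aryl ether of the trans-epoxy carbinol) | c2(cc(OCc9ccccc9)cc(OCc9ccccc9)c2)O[C@@H]([C@@H]7O[C@H]7c3c(OCc9ccccc9)cc(OCc9ccccc9)c4c3O[C@H](c8ccc(OCc9ccccc9)c(OCc9ccccc9)c8)[C@H](O[Si](C)(C)C(C)(C)C)C4)c8ccc(OCc9ccccc9)c(OCc9ccccc9)c8 | intermediate
13 | 5,7,3′,4′-tetra-O-benzylepicatechin-(4β→8)-[5,7,3′,4′-tetra-O-benzyl-3-O-TBS-epicatechin] | O[C@@H]1[C@@H](c3c(OCc9ccccc9)cc(OCc9ccccc9)c4c3O[C@H](c8ccc(OCc9ccccc9)c(OCc9ccccc9)c8)[C@H](O[Si](C)(C)C(C)(C)C)C4)c2c(OCc9ccccc9)cc(OCc9ccccc9)cc2O[C@@H]1c8ccc(OCc9ccccc9)c(OCc9ccccc9)c8 | intermediate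
14 | 4β-(2-ethoxyethoxy) derivative of 13 at middle C4 | O[C@@H]1[C@@H](c3c(OCc9ccccc9)cc(OCc9ccccc9)c4c3O[C@H](c8ccc(OCc9ccccc9)c(OCc9ccccc9)c8)[C@H](O[Si](C)(C)C(C)(C)C)[C@H]4OCCOCC)c2c(OCc9ccccc9)cc(OCc9ccccc9)cc2O[C@@H]1c8ccc(OCc9ccccc9)c(OCc9ccccc9)c8 | intermediate
15 | tribromide of 14 (top C6, top C8, middle C6) | O[C@@H]1[C@@H](c3c(OCc9ccccc9)c(Br)c(OCc9ccccc9)c4c3O[C@H](c8ccc(OCc9ccccc9)c(OCc9ccccc9)c8)[C@H](O[Si](C)(C)C(C)(C)C)[C@H]4OCCOCC)c2c(OCc9ccccc9)c(Br)c(OCc9ccccc9)c(Br)c2O[C@@H]1c8ccc(OCc9ccccc9)c(OCc9ccccc9)c8 | intermediate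
16 | (+)-catechin | O[C@H]1Cc2c(O)cc(O)cc2O[C@@H]1c1ccc(O)c(O)c1 | starting material
17 | 5,7,3′,4′-tetra-O-benzyl-(+)-catechin | O[C@H]1Cc2c(OCc9ccccc9)cc(OCc9ccccc9)cc2O[C@@H]1c1ccc(OCc9ccccc9)c(OCc9ccccc9)c1 | intermediate
18 | 3,5,7,3′,4′-penta-O-benzylcatechin | c9ccccc9CO[C@H]1Cc2c(OCc9ccccc9)cc(OCc9ccccc9)cc2O[C@@H]1c1ccc(OCc9ccccc9)c(OCc9ccccc9)c1 | intermediate
19 | 8-bromo-3,5,7,3′,4′-penta-O-benzylcatechin | c9ccccc9CO[C@H]1Cc2c(OCc9ccccc9)cc(OCc9ccccc9)c(Br)c2O[C@@H]1c1ccc(OCc9ccccc9)c(OCc9ccccc9)c1 | intermediate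
20 | 6,8-dibromo-tetra-O-benzylepicatechin-(4β→8)-[6-bromo-tetra-O-benzyl-3-O-TBS-epicatechin]-(4β→6)-[8-bromo-penta-O-benzylcatechin] | O[C@@H]1[C@@H](c3c(OCc9ccccc9)c(Br)c(OCc9ccccc9)c4c3O[C@H](c8ccc(OCc9ccccc9)c(OCc9ccccc9)c8)[C@H](O[Si](C)(C)C(C)(C)C)[C@H]4c5c(OCc9ccccc9)c(Br)c6c(c5OCc9ccccc9)C[C@H](OCc9ccccc9)[C@@H](c8ccc(OCc9ccccc9)c(OCc9ccccc9)c8)O6)c2c(OCc9ccccc9)c(Br)c(OCc9ccccc9)c(Br)c2O[C@@H]1c8ccc(OCc9ccccc9)c(OCc9ccccc9)c8 | intermediate
21 | desilylated trimer diol (top and middle 3-hydroxyls free) | O[C@@H]1[C@@H](c3c(OCc9ccccc9)c(Br)c(OCc9ccccc9)c4c3O[C@H](c8ccc(OCc9ccccc9)c(OCc9ccccc9)c8)[C@H](O)[C@H]4c5c(OCc9ccccc9)c(Br)c6c(c5OCc9ccccc9)C[C@H](OCc9ccccc9)[C@@H](c8ccc(OCc9ccccc9)c(OCc9ccccc9)c8)O6)c2c(OCc9ccccc9)c(Br)c(OCc9ccccc9)c(Br)c2O[C@@H]1c8ccc(OCc9ccccc9)c(OCc9ccccc9)c8 | intermediate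
22 | 3,4,5-tris(benzyloxy)benzoic acid | OC(=O)c1cc(OCc2ccccc2)c(OCc2ccccc2)c(OCc2ccccc2)c1 | starting material
23 | protected bis-gallate trimer (top and middle 3-O-[3,4,5-tris(benzyloxy)benzoyl]) | O=C(O[C@@H]1[C@@H](c3c(OCc9ccccc9)c(Br)c(OCc9ccccc9)c4c3O[C@H](c8ccc(OCc9ccccc9)c(OCc9ccccc9)c8)[C@H](OC(=O)c7cc(OCc9ccccc9)c(OCc9ccccc9)c(OCc9ccccc9)c7)[C@H]4c5c(OCc9ccccc9)c(Br)c6c(c5OCc9ccccc9)C[C@H](OCc9ccccc9)[C@@H](c8ccc(OCc9ccccc9)c(OCc9ccccc9)c8)O6)c2c(OCc9ccccc9)c(Br)c(OCc9ccccc9)c(Br)c2O[C@@H]1c8ccc(OCc9ccccc9)c(OCc9ccccc9)c8)c7cc(OCc9ccccc9)c(OCc9ccccc9)c(OCc9ccccc9)c7 | intermediate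
24 | epicatechin-3-O-gallate-(4β→8)-epicatechin-3-O-gallate-(4β→6)-catechin (CNP0154615.1) | O=C(O[C@@H]1[C@@H](c2c(O)cc(O)c3c2O[C@H](c2ccc(O)c(O)c2)[C@H](OC(=O)c2cc(O)c(O)c(O)c2)[C@H]3c2c(O)cc3c(c2O)C[C@H](O)[C@@H](c2ccc(O)c(O)c2)O3)c2c(O)cc(O)cc2O[C@@H]1c1ccc(O)c(O)c1)c1cc(O)c(O)c(O)c1 | target

**Step count and risks**

Total step count: 18. Longest linear sequence: 15 steps (steps 1–11 and 15–18); the bottom unit is made in a three-step branch (steps 12–14).

Steps most likely to fail:

Step 9 (ring closure). The BF3-bound oxirane may ionise and collapse by 1,2-hydride shift to the C3 ketone (Meinwald rearrangement), or the oxirane may be lost by premature ionisation during handling, before the arene closes the ring. The fallback sets out from 12 (used crude). Buffered methanolysis (MeOH, pyridinium p-toluenesulfonate cat., −20 °C) opens the oxirane at C4 to the storable 4-methoxy-3-hydroxy aryl ether F1 (C4 epimers, C2 and C3 unchanged). TMSOTf in CH2Cl2 at −78 °C then ionises the methoxy group, as in the activation of 4-alkoxyflavan-3-ols. The same benzylic cation, now without a Lewis-acid-bound alkoxide beside it, should be captured by the ortho carbon anti to O3, which comes back to the route at 13.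

Step 6 (asymmetric epoxidation). Conjugate addition of the hydroperoxide anion to the electron-rich, doubly ortho-substituted enone may be slow and poorly face-selective. The fallback sets out from 7 and 6. Direct α-chlorination of ketone 7 (N-chlorosuccinimide, p-toluenesulfonic acid cat., MeCN) gives 2-chloro-1-[3,4-bis(benzyloxy)phenyl]ethanone F2. An asymmetric Darzens condensation of this chloro ketone with aldehyde 6 under phase-transfer catalysis (N-[4-(trifluoromethyl)benzyl]cinchonidinium or N-[4-(trifluoromethyl)benzyl]cinchoninium bromide, LiOH·H2O, CH2Cl2, 0 °C) then forms the C3–C4 bond by enolate addition to the aldehyde and closes the trans-oxirane by intramolecular O-alkylation. The appropriate pseudoenantiomer of the catalyst is used, so that the (2R,3S) series is obtained, and the sequence comes back to the route at 9.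

Step 15 (4→6 coupling). Attack by the hindered, bromine-deactivated C6 may be slow, leaving the cation exposed to triflic acid long enough for acidolysis of the upper interflavan bond or capture by the free top hydroxyl. The fallback sets out from 15. Exchange of the 2-ethoxyethoxy group for a benzylthio group (BnSH, BF3·OEt2, CH2Cl2, −78 °C) gives the 4β-benzylthio tribromo dimer F3. Thiophilic activation (AgBF4, 2,6-di-tert-butyl-4-methylpyridine, THF, 0 °C) in the presence of 19 then generates the same cation without a strong protic acid and comes back to the route at 20.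

Further compounds
F1 | step 9 | 4-methoxy-3-hydroxy aryl ether from methanolysis of 12 (C4 epimers) | c2(cc(OCc9ccccc9)cc(OCc9ccccc9)c2)O[C@@H]([C@H](O)C(OC)c3c(OCc9ccccc9)cc(OCc9ccccc9)c4c3O[C@H](c8ccc(OCc9ccccc9)c(OCc9ccccc9)c8)[C@H](O[Si](C)(C)C(C)(C)C)C4)c8ccc(OCc9ccccc9)c(OCc9ccccc9)c8
F2 | step 6 | 2-chloro-1-[3,4-bis(benzyloxy)phenyl]ethanone | ClCC(=O)c1ccc(OCc2ccccc2)c(OCc2ccccc2)c1
F3 | step 15 | 4β-benzylthio analogue of 15 | O[C@@H]1[C@@H](c3c(OCc9ccccc9)c(Br)c(OCc9ccccc9)c4c3O[C@H](c8ccc(OCc9ccccc9)c(OCc9ccccc9)c8)[C@H](O[Si](C)(C)C(C)(C)C)[C@H]4SCc9ccccc9)c2c(OCc9ccccc9)c(Br)c(OCc9ccccc9)c(Br)c2O[C@@H]1c8ccc(OCc9ccccc9)c(OCc9ccccc9)c8
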